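**Retrosynthetic overview**

- The strategy rests on one feature: the formyl carbon C7 sits on C1 of the single benzene ring, para to the oxygen on C4, and the ring has no C–H left (Br on C2, C3 and C6, O on C4 and C5). C7 can therefore be carried as a methyl group and oxidised last by electron transfer.
- Target ⇒ 2,3,6-tribromo-4,5-dimethoxybenzaldehyde dimethyl acetal: the two aryl ethers and the acetal are cleaved together by BBr3.
- Acetal ⇒ 2,3,6-tribromo-4,5-dimethoxytoluene and two methanol: both C7–O bonds are made by anodic side-chain oxidation.
- Tribromodimethoxytoluene ⇒ 3,4-dimethoxytoluene and bromine: three C–Br bonds by exhaustive ring bromination.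
- No ring is formed in the route; the benzene ring comes with the starting material.

Key step: step 2

Assumption: the electrolysis is run in an undivided cell in which 2,6-lutidine carries protons from anode to cathode and is regenerated there. The two ring oxygens stay methylated until the last step, because a free catechol would be oxidised to the o-quinone at the anode.

**Step 1**
Reactants: 1 3,4-dimethoxytoluene; 2 bromine
Product: 6 2,3,6-tribromo-4,5-dimethoxytoluene, via 2-bromo-4,5-dimethoxytoluene 3 (not isolated), via 2,3-dibromo-4,5-dimethoxytoluene 4 (not isolated), via 2,6-dibromo-3,4-dimethoxytoluene 5 (not isolated)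
Conditions: Br2 (4.5 equiv), FeBr3 (5 mol %), CH2Cl2, 0 °C to reflux, dark; aq. Na2S2O3
Reagents that add atoms: bromine, BrBr
Why: Electrophilic aromatic bromination: each of the three free ring positions is ortho or para to a methoxy group, so FeBr3-activated bromine should substitute all of them, passing through monobromide 3 and then either dibromide 4 or 5 (both converge on 6), while the dark ionic conditions should keep bromine off the methyl group.

**Step 2**
Reactants: 6 2,3,6-tribromo-4,5-dimethoxytoluene; 7 methanol
Product: 9 2,3,6-tribromo-4,5-dimethoxybenzaldehyde dimethyl acetal, via 2,3,6-tribromo-4,5-dimethoxybenzyl methyl ether 8 (not isolated)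
Conditions: graphite anode, Pt cathode, undivided cell, constant current 5 mA/cm2, 4.5 F/mol; LiClO4 (0.1 M), 2,6-lutidine (1 equiv), MeOH/CH2Cl2 4:1, 20 °C
Reagents that add atoms: methanol, CO
Why: The arene is oxidised at the anode to its radical cation, which loses a proton from the C7 methyl group to 2,6-lutidine; the benzyl radical is oxidised to a cation stabilised through the ring by the C4 methoxy oxygen and is captured by methanol to give ether 8, and a second pass of the same electron, proton, electron, nucleophile sequence turns 8 into acetal 9. The closest known reaction type is the anodic side-chain methoxylation of 4-methoxytoluenes to benzaldehyde dimethyl acetals. No ring is closed and no stereocenter is formed. The step needs side-chain deprotonation to win over ipso addition of methanol at C4, C5 or the bromine-bearing C2 (para to the C5 methoxy group); the near-neutral, lutidine-buffered and methoxide-free medium should favour proton loss from the radical cation over nucleophilic attack on the ring. Over-oxidation should be held back because the CH(OMe)2 group, wedged between the C2 and C6 bromines, keeps its remaining C–H bond in the ring plane and out of overlap with the π system, and because the charge is limited to little more than 4 F/mol. Proton reduction at the Pt cathode occurs well positive of the potential for C–Br reduction, so the three bromines should stay in place.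

**Step 3**
Reactants: 9 2,3,6-tribromo-4,5-dimethoxybenzaldehyde dimethyl acetal
Product: 12 2,3,6-tribromo-4,5-dihydroxybenzaldehyde, via 2,3,6-tribromo-4,5-dimethoxybenzaldehyde 10 (not isolated), via 2,4,6,7-tetrabromo-1,3,2-benzodioxaborole-5-carbaldehyde 11 (not isolated)
Conditions: BBr3 (5 equiv), CH2Cl2, −78 °C to 20 °C; then H2O, 0 °C to 20 °C
Reagents that add atoms: none
Why: Lewis-acid ether cleavage: BBr3 first ionises the acetal and bromide dealkylates the oxocarbenium ion to aldehyde 10, then both aryl methyl ethers are cleaved by SN2 attack of bromide on the boron-bound O-methyl groups to give cyclic bromoborate 11, which water hydrolyses to the catechol, and the aryl C–Br bonds are inert to the reagent.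

**Compound list**

1 | 3,4-dimethoxytoluene | Cc1ccc(OC)c(OC)c1 | starting material
2 | bromine | BrBr | starting material
3 | 2-bromo-4,5-dimethoxytoluene | Cc1cc(OC)c(OC)cc1Br | intermediate
4 | 2,3-dibromo-4,5-dimethoxytoluene | Cc1cc(OC)c(OC)c(Br)c1Br | intermediate
5 | 2,6-dibromo-3,4-dimethoxytoluene | Cc1c(Br)cc(OC)c(OC)c1Br | intermediate
6 | 2,3,6-tribromo-4,5-dimethoxytoluene | Cc1c(Br)c(Br)c(OC)c(OC)c1Br | intermediate
7 | methanol | CO | starting material
8 | 2,3,6-tribromo-4,5-dimethoxybenzyl methyl ether | COCc1c(Br)c(Br)c(OC)c(OC)c1Br | intermediate
9 | 2,3,6-tribromo-4,5-dimethoxybenzaldehyde dimethyl acetal | COC(OC)c1c(Br)c(Br)c(OC)c(OC)c1Br | intermediate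
10 | 2,3,6-tribromo-4,5-dimethoxybenzaldehyde | O=Cc1c(Br)c(Br)c(OC)c(OC)c1Br | intermediate
11 | 2,4,6,7-tetrabromo-1,3,2-benzodioxaborole-5-carbaldehyde | O=Cc1c(Br)c(Br)c2OB(Br)Oc2c1Br | intermediate
12 | 2,3,6-tribromo-4,5-dihydroxybenzaldehyde | O=Cc1c(Br)c(O)c(O)c(Br)c1Br | target

**Step count**

Total steps: 3. Longest linear sequence: 3.

**Steps most likely to fail**

1. Step 2. Three bromines and two methoxy groups twisted out of the ring plane raise the oxidation potential of 6, so discharge of methanol may compete with oxidation of the substrate. Methanol may also add ipso to the radical cation with loss of bromide or ketal formation, and the second oxidation may stall at the benzyl ether stage. The fallback leaves electrochemistry and sets out from 6. Wohl–Ziegler bromination (N-bromosuccinimide, AIBN, PhCF3, reflux) should give 2,3,6-tribromo-4,5-dimethoxybenzyl bromide F1. Kornblum oxidation (DMSO, NaHCO3, 100 °C) should then give aldehyde 10, here isolated. The route is rejoined at 10, which is taken on to 12 with BBr3 as in step 3.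

2. Step 1. Substitution at the last, most crowded ring position may stay incomplete, and forcing it may bring radical bromination of the methyl group or acid cleavage of a methyl ether. The fallback brominates the much more reactive free catechol. It sets out from bromine 2, used on purchased 4-methylcatechol F2 in place of 1. Br2 (3.3 equiv) in AcOH at 20 °C should give 3,4,6-tribromo-5-methylbenzene-1,2-diol F3. Double Williamson O-methylation (MeI, K2CO3, DMF, 40 °C) then returns to the route at 6.

3. Step 3. Bromide may add to the boron-activated formyl group, giving a benzylic gem-dibromide that hydrolyses slowly between the two ortho bromines, or cleavage of the second, hindered ether may stay incomplete. The fallback separates the two operations and avoids the halide Lewis acid. It sets out from 9. Hydrolysis of the acetal (2 M HCl, THF, 20 °C) should give aldehyde 10, isolated. Protic ether cleavage (48% HBr, AcOH, reflux) then reaches 12.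

**Further compounds**

F1 | step 2 | 2,3,6-tribromo-4,5-dimethoxybenzyl bromide | BrCc1c(Br)c(Br)c(OC)c(OC)c1Br
F2 | step 1 | 4-methylcatechol (4-methylbenzene-1,2-diol) | Cc1ccc(O)c(O)c1
F3 | step 1 | 3,4,6-tribromo-5-methylbenzene-1,2-diol | Cc1c(Br)c(Br)c(O)c(O)c1Br
F0 | step 3 | none | none
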